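The dihydropyran ring C of the isoflavan is cut away from ring A at two bonds: benzylic C4–C4a and aryl ether O1–C8a. One palladium/norbornene (Catellani-type) annulation makes both, joining a plain aryl iodide (silylated 5-iodo-2-prenylphenol) to an (R)-3-bromo-2-arylpropan-1-ol that already holds ring B and C3. The step exploits that C8a and C4a are neighbouring ring-A carbons: one C–I bond at C8a serves as ipso handle for oxygen and as relay to the ortho C–H at C4a, while the C7 silyloxy group shields C8. The bromohydrin arises by strain-releasing, squaramide-catalysed enantioselective opening of a 3-aryloxetane with TMSBr.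

Key step: step 8

Remarks: isoflavan numbering is used (O1, C2, C3, C4, C4a, C5–C8, C8a; ring A is the benzo ring of the chroman, ring B the 3-aryl group, ring C the dihydropyran). The target is the (3R) enantiomer as drawn. Assumption: the squaramide enantiomer used in step 7 is the one that delivers the (R)-bromohydrin; the sense of induction is to be assigned on the first run (chiral HPLC and Mosher ester), and the antipodal catalyst is used if it proves opposite.

**Step 1**
Reactants: 1 3-iodophenol
Product: 2 5-iodo-2-(3-methylbut-2-en-1-yl)phenol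
Conditions: NaH (1.0 equiv), toluene, 0 °C; prenyl bromide (1.0 equiv), 0 °C to rt
Reagents that add atoms: prenyl bromide (1-bromo-3-methylbut-2-ene), CC(C)=CCBr
Why: ortho-selective C-allylation of a sodium phenoxide in a non-polar medium (tight ion pair, SN2 at the primary carbon, ortho-dienone then tautomerisation), in which the ortho carbon flanked by iodine is shielded so that the free ortho carbon should react.

**Step 2**
Reactants: 2 5-iodo-2-(3-methylbut-2-en-1-yl)phenol
Product: 3 [5-iodo-2-(3-methylbut-2-en-1-yl)phenoxy]tri(propan-2-yl)silane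
Conditions: TIPSCl, imidazole, DMF, rt
Reagents that add atoms: chlorotri(propan-2-yl)silane (TIPSCl), CC(C)[Si](Cl)(C(C)C)C(C)C
Why: standard silylation of a phenol, giving a bulky aryl silyl ether that should tolerate carbonate base in step 8 and that shields the neighbouring ring C–H.

**Step 3**
Reactants: 4 4-bromoresorcinol (4-bromobenzene-1,3-diol)
Product: 5 2-bromo-5-{[tri(propan-2-yl)silyl]oxy}phenol
Conditions: TIPSCl (1.0 equiv), imidazole, CH2Cl2, −20 to 0 °C
Reagents that add atoms: chlorotri(propan-2-yl)silane (TIPSCl), CC(C)[Si](Cl)(C(C)C)C(C)C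
Why: sterically controlled monosilylation, in which the hydroxyl para to bromine is open while the hydroxyl ortho to bromine is hindered, as in known mono-O-functionalisations of 4-bromoresorcinol.

**Step 4**
Reactants: 5 2-bromo-5-{[tri(propan-2-yl)silyl]oxy}phenol
Product: 6 {4-bromo-3-[(2-methylbut-3-yn-2-yl)oxy]phenoxy}tri(propan-2-yl)silane
Conditions: 3-chloro-3-methylbut-1-yne, DBU, CuCl2·2H2O (cat.), MeCN, 0 °C
Reagents that add atoms: 3-chloro-3-methylbut-1-yne, CC(C)(Cl)C#C
Why: copper-catalysed O-propargylation of a phenol with a tertiary propargylic chloride, a standard entry to aryl 1,1-dimethylpropargyl ethers even for ortho-substituted phenols.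

**Step 5**
Reactants: 6 {4-bromo-3-[(2-methylbut-3-yn-2-yl)oxy]phenoxy}tri(propan-2-yl)silane
Product: 8 [(8-bromo-2,2-dimethyl-2H-chromen-5-yl)oxy]tri(propan-2-yl)silane, via ortho-allenylphenol 7 (not isolated)
Conditions: PhNEt2, 170 °C
Reagents that add atoms: none
Why: aromatic propargyl Claisen rearrangement to the only free ortho carbon (the other bears bromine), followed by 1,5-hydrogen shift and oxa-6π electrocyclisation, should give the 2,2-dimethylchromene with the pyran oxygen next to bromine.

**Step 6**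
Reactants: 8 [(8-bromo-2,2-dimethyl-2H-chromen-5-yl)oxy]tri(propan-2-yl)silane; 9 3-bromooxetane
Product: 10 {[2,2-dimethyl-8-(oxetan-3-yl)-2H-chromen-5-yl]oxy}tri(propan-2-yl)silane
Conditions: NiI2 (10 mol%), 4,4'-di-tert-butyl-2,2'-bipyridine (10 mol%), NaI (25 mol%), Zn dust (2 equiv), DMA, 60 °C
Reagents that add atoms: none
Why: nickel-catalysed reductive cross-electrophile coupling of an aryl bromide with a secondary alkyl bromide, in which the oxetan-3-yl radical is captured by the arylnickel species; silyl ether and chromene are inert to zinc and nickel under these conditions.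

**Step 7**
Reactants: 10 {[2,2-dimethyl-8-(oxetan-3-yl)-2H-chromen-5-yl]oxy}tri(propan-2-yl)silane
Product: 12 (2R)-3-bromo-2-(2,2-dimethyl-5-{[tri(propan-2-yl)silyl]oxy}-2H-chromen-8-yl)propan-1-ol, via silyl ether 11 (not isolated)
Conditions: TMSBr (1.2 equiv), chiral arylpyrrolidine-derived squaramide hydrogen-bond-donor catalyst (5 mol%), tBuOMe, −78 °C; then MeOH, PPTS (cat.), 0 °C
Reagents that add atoms: bromotrimethylsilane (TMSBr), C[Si](C)(C)Br
Why: hydrogen-bond-donor-catalysed desymmetrising ring opening of a prochiral 3-aryloxetane, in which the squaramide-bound bromide of the O-silyl oxetanium ion pair attacks one of the two enantiotopic CH2 groups by SN2 with release of ring strain and so sets the C3 stereocenter under catalyst control; mild methanolysis then frees the primary alcohol without touching the aryl TIPS ether.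

**Step 8**
Reactants: 3 [5-iodo-2-(3-methylbut-2-en-1-yl)phenoxy]tri(propan-2-yl)silane; 12 (2R)-3-bromo-2-(2,2-dimethyl-5-{[tri(propan-2-yl)silyl]oxy}-2H-chromen-8-yl)propan-1-ol (1.3 equiv)
Product: 13 {[(3R)-3-(2,2-dimethyl-5-{[tri(propan-2-yl)silyl]oxy}-2H-chromen-8-yl)-6-(3-methylbut-2-en-1-yl)-3,4-dihydro-2H-chromen-7-yl]oxy}tri(propan-2-yl)silane
Conditions: Pd(OAc)2 (10 mol%), XPhos (20 mol%), 1-methylbicyclo[2.2.1]hept-2-ene (bridgehead-substituted norbornene, 1.0 equiv), Cs2CO3 (3 equiv), 1,4-dioxane, 100 °C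
Reagents that add atoms: none
Why: Proposed new method: in this Catellani-type [3+3] annulation zerovalent palladium inserts into the C–I bond of 3, the arylpalladium adds across the norbornene and palladates the ortho C–H bond remote from the silyloxy group, and the resulting aryl–norbornyl palladacycle takes up the primary C–Br bond of 12 by SN2-type oxidative addition to tetravalent palladium and forges the aryl–CH2 bond by reductive elimination. The bridgehead substituent then forces β-carbon elimination of the norbornene, and the tethered alkoxide closes ring C by aryl C–O reductive elimination from a seven-membered oxapalladacycle, so the six-membered ring is closed by an intermolecular ortho C–C bond followed by an intramolecular ipso C–O bond. The closest known reaction types are the palladium/norbornene annulations of aryl iodides with epoxides to 2,3-dihydrobenzofurans and with bromoalkylamines to tetrahydroquinolines; the use of a 3-bromopropan-1-ol to make a chroman is the untested extension. No stereocenter is created: C3 arrives from 12, is never bonded to palladium and carries no acidic hydrogen, so the R configuration should be retained. The step needs a single ortho alkylation at the right C–H bond, which the bulky OTIPS group beside the other ortho carbon and the bridgehead-substituted norbornene should secure; carbonate in dioxane should keep oxetane re-closure and HBr loss from 12 slow, and the intramolecular alkoxide should outrun Heck reaction at the chromene and prenyl alkenes.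

**Step 9**
Reactants: 13 bis-TIPS ether of the target
Product: 14 (3R)-3-(5-hydroxy-2,2-dimethyl-2H-chromen-8-yl)-6-(3-methylbut-2-en-1-yl)-3,4-dihydro-2H-chromen-7-ol (CNP0332706.1)
Conditions: TBAF (2.5 equiv), AcOH (2.5 equiv), THF, 0 °C to rt
Reagents that add atoms: none
Why: fluoride-induced cleavage of both aryl silyl ethers under buffered, non-acidic conditions, which should spare the ortho-prenylphenol (no acid-induced cyclisation), the chromene and the C3 stereocenter.

**Compound list**
1 | 3-iodophenol | Oc1cccc(I)c1 | starting material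
2 | 5-iodo-2-(3-methylbut-2-en-1-yl)phenol | CC(C)=CCc1ccc(I)cc1O | intermediate
3 | [5-iodo-2-(3-methylbut-2-en-1-yl)phenoxy]tri(propan-2-yl)silane | CC(C)=CCc1ccc(I)cc1O[Si](C(C)C)(C(C)C)C(C)C | intermediate
4 | 4-bromoresorcinol (4-bromobenzene-1,3-diol) | Oc1ccc(Br)c(O)c1 | starting material
5 | 2-bromo-5-{[tri(propan-2-yl)silyl]oxy}phenol | Oc1cc(O[Si](C(C)C)(C(C)C)C(C)C)ccc1Br | intermediate
6 | {4-bromo-3-[(2-methylbut-3-yn-2-yl)oxy]phenoxy}tri(propan-2-yl)silane | C#CC(C)(C)Oc1cc(O[Si](C(C)C)(C(C)C)C(C)C)ccc1Br | intermediate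
7 | 6-bromo-2-(3-methylbuta-1,2-dien-1-yl)-3-{[tri(propan-2-yl)silyl]oxy}phenol (ortho-allenylphenol, not isolated) | CC(C)=C=Cc1c(O)c(Br)ccc1O[Si](C(C)C)(C(C)C)C(C)C | intermediate
8 | [(8-bromo-2,2-dimethyl-2H-chromen-5-yl)oxy]tri(propan-2-yl)silane | CC1(C)C=Cc2c(O[Si](C(C)C)(C(C)C)C(C)C)ccc(Br)c2O1 | intermediate
9 | 3-bromooxetane | BrC1COC1 | starting material
10 | {[2,2-dimethyl-8-(oxetan-3-yl)-2H-chromen-5-yl]oxy}tri(propan-2-yl)silane | CC1(C)C=Cc2c(O[Si](C(C)C)(C(C)C)C(C)C)ccc(C3COC3)c2O1 | intermediate
11 | {[(2R)-3-bromo-2-(2,2-dimethyl-5-{[tri(propan-2-yl)silyl]oxy}-2H-chromen-8-yl)propyl]oxy}trimethylsilane (not isolated) | C[Si](C)(C)OC[C@@H](c1ccc(O[Si](C(C)C)(C(C)C)C(C)C)c2c1OC(C)(C)C=C2)CBr | intermediate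
12 | (2R)-3-bromo-2-(2,2-dimethyl-5-{[tri(propan-2-yl)silyl]oxy}-2H-chromen-8-yl)propan-1-ol | OC[C@@H](c1ccc(O[Si](C(C)C)(C(C)C)C(C)C)c2c1OC(C)(C)C=C2)CBr | intermediate
13 | {[(3R)-3-(2,2-dimethyl-5-{[tri(propan-2-yl)silyl]oxy}-2H-chromen-8-yl)-6-(3-methylbut-2-en-1-yl)-3,4-dihydro-2H-chromen-7-yl]oxy}tri(propan-2-yl)silane | CC(C)=CCc1cc2c(cc1O[Si](C(C)C)(C(C)C)C(C)C)OC[C@@H](c1ccc(O[Si](C(C)C)(C(C)C)C(C)C)c3c1OC(C)(C)C=C3)C2 | intermediate
14 | (3R)-3-(5-hydroxy-2,2-dimethyl-2H-chromen-8-yl)-6-(3-methylbut-2-en-1-yl)-3,4-dihydro-2H-chromen-7-ol (CNP0332706.1) | CC(C)=CCc1cc2c(cc1O)OC[C@@H](c1ccc(O)c3c1OC(C)(C)C=C3)C2 | target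

Total step count: 9. Longest linear sequence: 7 steps (4 → 5 → 6 → 8 → 10 → 12 → 13 → 14; steps 3 to 9).

**Steps most likely to fail**

1. Step 8 (proposed new method). What may go wrong:
   - the norbornene may not be extruded after the first ortho alkylation, so the aryl–norbornyl species is diverted;
   - the palladium alkoxide may undergo β-hydride elimination instead of C–O reductive elimination;
   - 12 may lose HBr or re-close to the oxetane under carbonate before it is taken up;
   - a silyl ether may be cleaved prematurely by carbonate.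

   Fallback (known chemistry, the two bonds made in separate steps), setting out from 12 and coming back at 13: 12 is silylated (TBSCl, imidazole, CH2Cl2) to tert-butyl{[(2R)-3-bromo-2-(2,2-dimethyl-5-{[tri(propan-2-yl)silyl]oxy}-2H-chromen-8-yl)propyl]oxy}dimethylsilane F1. LiCl-mediated zinc insertion (Zn dust, LiCl, THF, 50 °C) converts F1 into the alkylzinc bromide F2. In parallel, commercial 3-bromo-4-iodophenol is ortho-prenylated as in step 1 to 5-bromo-4-iodo-2-(3-methylbut-2-en-1-yl)phenol F3 and silylated (TIPSCl, imidazole) to [5-bromo-4-iodo-2-(3-methylbut-2-en-1-yl)phenoxy]tri(propan-2-yl)silane F4. Negishi coupling of F2 with F4 (Pd(OAc)2, SPhos, THF, rt) should take place at the C–I bond only and give the 2-bromoaryl TBS ether F5. CSA-catalysed methanolysis of the primary TBS ether at 0 °C should give the bromoaryl alcohol F6. Intramolecular Buchwald–Hartwig etherification (Pd(OAc)2, 2-(di-tert-butylphosphino)-1,1'-binaphthyl, Cs2CO3, toluene, 80 °C) then closes ring C to 13.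

2. Step 1. What may go wrong: O-alkylation, para- or double C-alkylation, and attack at the ortho carbon next to iodine may compete, so the wanted isomer forms in low amount and is hard to separate.

   Fallback with the regiochemistry fixed by an ortho-formyl group, setting out from 1 and coming back at 3: magnesium-mediated ortho-formylation of 1 (MgCl2, Et3N, paraformaldehyde, MeCN, reflux) should give 2-hydroxy-4-iodobenzaldehyde F7. Silylation (TIPSCl, imidazole, DMF) gives 4-iodo-2-{[tri(propan-2-yl)silyl]oxy}benzaldehyde F8. Reduction (NaBH4, MeOH, 0 °C) gives (4-iodo-2-{[tri(propan-2-yl)silyl]oxy}phenyl)methanol F9. Appel bromination (CBr4, PPh3, CH2Cl2, 0 °C) gives [2-(bromomethyl)-5-iodophenoxy]tri(propan-2-yl)silane F10. Copper-catalysed coupling with 2-methylprop-1-enylmagnesium bromide (CuI cat., THF, −20 °C) attaches the remaining four carbons of the prenyl group and gives 3 directly.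

3. Step 6. What may go wrong: oxidative addition of the electron-rich, ortho-alkoxy aryl bromide to nickel may be slow, so that reductive dimerisation or reduction of 3-bromooxetane and hydrodebromination of 8 dominate.

   Fallback with the aryl group as nucleophile, setting out from 8 and coming back at 10: bromine–lithium exchange and borylation (nBuLi, THF, −78 °C; B(OiPr)3; aqueous NH4Cl) should give (2,2-dimethyl-5-{[tri(propan-2-yl)silyl]oxy}-2H-chromen-8-yl)boronic acid F11. Nickel-catalysed Suzuki coupling of F11 with commercial 3-iodooxetane (NiI2, trans-2-aminocyclohexanol hydrochloride, NaHMDS, iPrOH, 80 °C, short heating) gives 10.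

**Further compounds**
F1 | step 8 | tert-butyl{[(2R)-3-bromo-2-(2,2-dimethyl-5-{[tri(propan-2-yl)silyl]oxy}-2H-chromen-8-yl)propyl]oxy}dimethylsilane | CC(C)(C)[Si](C)(C)OC[C@@H](c1ccc(O[Si](C(C)C)(C(C)C)C(C)C)c2c1OC(C)(C)C=C2)CBr
F2 | step 8 | bromo[(2R)-3-{[tert-butyl(dimethyl)silyl]oxy}-2-(2,2-dimethyl-5-{[tri(propan-2-yl)silyl]oxy}-2H-chromen-8-yl)propyl]zinc | CC(C)(C)[Si](C)(C)OC[C@@H](c1ccc(O[Si](C(C)C)(C(C)C)C(C)C)c2c1OC(C)(C)C=C2)C[Zn]Br
F3 | step 8 | 5-bromo-4-iodo-2-(3-methylbut-2-en-1-yl)phenol | CC(C)=CCc1cc(I)c(Br)cc1O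
F4 | step 8 | [5-bromo-4-iodo-2-(3-methylbut-2-en-1-yl)phenoxy]tri(propan-2-yl)silane | CC(C)=CCc1cc(I)c(Br)cc1O[Si](C(C)C)(C(C)C)C(C)C
F5 | step 8 | {[(2R)-3-[2-bromo-5-(3-methylbut-2-en-1-yl)-4-{[tri(propan-2-yl)silyl]oxy}phenyl]-2-(2,2-dimethyl-5-{[tri(propan-2-yl)silyl]oxy}-2H-chromen-8-yl)propyl]oxy}(tert-butyl)dimethylsilane | CC(C)(C)[Si](C)(C)OC[C@@H](c1ccc(O[Si](C(C)C)(C(C)C)C(C)C)c2c1OC(C)(C)C=C2)Cc1cc(CC=C(C)C)c(O[Si](C(C)C)(C(C)C)C(C)C)cc1Br
F6 | step 8 | (2R)-3-[2-bromo-5-(3-methylbut-2-en-1-yl)-4-{[tri(propan-2-yl)silyl]oxy}phenyl]-2-(2,2-dimethyl-5-{[tri(propan-2-yl)silyl]oxy}-2H-chromen-8-yl)propan-1-ol | OC[C@@H](c1ccc(O[Si](C(C)C)(C(C)C)C(C)C)c2c1OC(C)(C)C=C2)Cc1cc(CC=C(C)C)c(O[Si](C(C)C)(C(C)C)C(C)C)cc1Br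
F7 | step 1 | 2-hydroxy-4-iodobenzaldehyde | O=Cc1ccc(I)cc1O
F8 | step 1 | 4-iodo-2-{[tri(propan-2-yl)silyl]oxy}benzaldehyde | O=Cc1ccc(I)cc1O[Si](C(C)C)(C(C)C)C(C)C
F9 | step 1 | (4-iodo-2-{[tri(propan-2-yl)silyl]oxy}phenyl)methanol | OCc1ccc(I)cc1O[Si](C(C)C)(C(C)C)C(C)C
F10 | step 1 | [2-(bromomethyl)-5-iodophenoxy]tri(propan-2-yl)silane | BrCc1ccc(I)cc1O[Si](C(C)C)(C(C)C)C(C)C
F11 | step 6 | (2,2-dimethyl-5-{[tri(propan-2-yl)silyl]oxy}-2H-chromen-8-yl)boronic acid | CC1(C)C=Cc2c(O[Si](C(C)C)(C(C)C)C(C)C)ccc(B(O)O)c2O1
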